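**Plan**

- Retrosynthesis: the oxirane C2–O bond and the C3–C4 bond are cut together, giving an α-chloro methyl ketone and an (E)-allyl bromide. Then the aryl ether O–C1 bond is cut (to isofraxidin), then the C5=C6 olefin of the bromide (metathesis).
- Forward: D-threonine supplies C1–C3 and the C3 methyl (NH2 to Cl, CO2H to CH2OH, ether formation, CHOH to ketone). A cross metathesis supplies C4–C7. The last step joins the halves and closes the oxirane, the only ring that is made; the coumarin bicycle is bought.
- Enabling feature: oxirane carbon C3 bears O, CH3 and the allylic C4H2 and is bonded to the O-bearing C2, so the ring is the closed form of a tertiary chlorohydrin of a methyl ketone. The far allyl terminus C6 is flanked by the quaternary carbinol C7, which should force bond formation at C4.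
- Stereochemistry: C2 comes from D-threonine (Cl for NH2 with retention, then inversion on ring closure). C3 is set by Cornforth/Felkin–Anh 1,2-induction from C2–Cl. The 5E olefin comes from the metathesis and is kept in the allylindium step.

Key step: step 6

Remark: side-chain locants C1–C8 count from the aryl-ether CH2 (C1) through the oxirane carbons (C2, C3) to the carbinol carbon (C7); D-threonine, isofraxidin, 2-methylbut-3-en-2-ol and (E)-1,4-dibromobut-2-ene are taken as purchased.

**Route**

Step 1
Reactants: 1 D-threonine [(2R,3S)-2-amino-3-hydroxybutanoic acid]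
Product: 2 (2R,3S)-2-chloro-3-hydroxybutanoic acid
Conditions: NaNO2, 6 M HCl, −5 °C to rt
Reagents that add atoms: hydrochloric acid, Cl
Why: Diazotisation of an α-amino acid in hydrochloric acid replaces NH2 by Cl with net retention (double inversion through the α-lactone), a standard chiral-pool transformation of serine and threonine, so C2 keeps the D configuration and C3 is untouched.

Step 2
Reactants: 2 (2R,3S)-2-chloro-3-hydroxybutanoic acid
Product: 3 (2S,3S)-2-chlorobutane-1,3-diol
Conditions: BH3·THF, THF, 0 °C to rt; then MeOH, evaporate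
Reagents that add atoms: none
Why: Borane reduction of a free carboxylic acid leaves the C–Cl bond and both stereocentres alone (the change of the C2 descriptor from R to S is a priority change only), and the non-aqueous work-up avoids loss of the water-soluble diol and base-induced epoxide formation.

Step 3
Reactants: 3 (2S,3S)-2-chlorobutane-1,3-diol; 4 isofraxidin (7-hydroxy-6,8-dimethoxy-2H-chromen-2-one)
Product: 5 7-{[(2S,3S)-2-chloro-3-hydroxybutyl]oxy}-6,8-dimethoxy-2H-chromen-2-one
Conditions: PPh3, DIAD, THF, 0 °C to rt
Reagents that add atoms: none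
Why: Mitsunobu etherification, in which the acidic 7-OH of the coumarin should be alkylated through the primary alkoxyphosphonium in preference to the hindered secondary one next to CHCl; no stereocentre is involved.

Step 4
Reactants: 5 7-{[(2S,3S)-2-chloro-3-hydroxybutyl]oxy}-6,8-dimethoxy-2H-chromen-2-one
Product: 6 7-{[(2S)-2-chloro-3-oxobutyl]oxy}-6,8-dimethoxy-2H-chromen-2-one
Conditions: Dess–Martin periodinane, CH2Cl2, 0 °C to rt; non-basic work-up, used crude
Reagents that add atoms: none
Why: Dess–Martin oxidation of the secondary alcohol runs without base, so neither enolisation at C2 nor E1cB loss of the coumarin phenoxide should be triggered, and the 2S chloride is carried unchanged.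

Step 5
Reactants: 7 2-methylbut-3-en-2-ol; 8 (E)-1,4-dibromobut-2-ene
Product: 9 (3E)-5-bromo-2-methylpent-3-en-2-ol
Conditions: Hoveyda–Grubbs II (cat.), 7 in excess, CH2Cl2, 40 °C
Reagents that add atoms: none
Why: Olefin cross metathesis between a slowly homodimerising tertiary allylic alcohol and a symmetrical allylic dibromide should give the E-disubstituted olefin under thermodynamic control, each dibromide delivering two bromoallyl units.

Step 6
Reactants: 6 7-{[(2S)-2-chloro-3-oxobutyl]oxy}-6,8-dimethoxy-2H-chromen-2-one; 9 (3E)-5-bromo-2-methylpent-3-en-2-ol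
Product: 11 7-{[(2R,3R)-3-[(2E)-4-hydroxy-4-methylpent-2-en-1-yl]-3-methyloxiran-2-yl]methoxy}-6,8-dimethoxy-2H-chromen-2-one, via chlorohydrin 10 (not isolated)
Conditions: In powder, THF/H2O, 0 °C to rt; then K2CO3, MeOH, rt
Reagents that add atoms: none
Why: Proposed new method: indium inserts into the allylic C–Br bond of 9 and the allylindium adds to the ketone of 6 at its CH2 terminus, either through its 1,3-metallotropic isomer in a six-membered transition state with the carbinol group pseudo-equatorial (hence 5E) or by direct SE2 at the CH2–In carbon, because the other terminus is neopentyl-like and would have to create two adjacent congested centres; carbonate then converts the tertiary alkoxide of 10 into the oxirane by intramolecular SN2 displacement of chloride. The closest known reaction types are the indium-mediated Barbier allylation of α-chloro ketones to chlorohydrins that close to epoxides (the first half of the Cornforth olefin synthesis) and the α-selective coupling of γ-tert-butyl- and γ-silyl-allyl bromides with aldehydes; what is untested is α-regiochemistry with a ketone acceptor and a free hydroxyl in the allyl partner. The oxirane closes in a 3-exo-tet mode with inversion at C2, which turns the 2S chloride into the 2R ring carbon. The new quaternary centre C3 is set by 1,2-induction from the C2–Cl stereocentre (Cornforth/polar Felkin–Anh: C–Cl opposed to C=O, attack past H and not past CH2OAr), which places CH2OAr and the new chain trans on the ring, that is 3R. The step needs α- over γ-regioselectivity, E geometry, addition to the ketone and not to the coumarin lactone, and no β-elimination of the phenoxide; these should be secured by the steric block at the γ-carbon, the equatorial preference of the carbinol group, the low basicity and carbonyl selectivity of allylindium in water, and the near-neutral medium until the ketone is consumed.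

**Compound list**

1 | D-threonine, (2R,3S)-2-amino-3-hydroxybutanoic acid | C[C@@H]([C@H](C(=O)O)N)O | starting material
2 | (2R,3S)-2-chloro-3-hydroxybutanoic acid | C[C@@H]([C@H](C(=O)O)Cl)O | intermediate
3 | (2S,3S)-2-chlorobutane-1,3-diol | C[C@@H]([C@H](CO)Cl)O | intermediate
4 | isofraxidin, 7-hydroxy-6,8-dimethoxy-2H-chromen-2-one | COc1cc2ccc(=O)oc2c(OC)c1O | starting material
5 | 7-{[(2S,3S)-2-chloro-3-hydroxybutyl]oxy}-6,8-dimethoxy-2H-chromen-2-one | COc1cc2ccc(=O)oc2c(OC)c1OC[C@H](Cl)[C@H](C)O | intermediate
6 | 7-{[(2S)-2-chloro-3-oxobutyl]oxy}-6,8-dimethoxy-2H-chromen-2-one | COc1cc2ccc(=O)oc2c(OC)c1OC[C@H](Cl)C(C)=O | intermediate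
7 | 2-methylbut-3-en-2-ol | CC(C)(O)C=C | starting material
8 | (E)-1,4-dibromobut-2-ene | BrC/C=C/CBr | starting material
9 | (3E)-5-bromo-2-methylpent-3-en-2-ol | CC(C)(O)/C=C/CBr | intermediate
10 | 7-{[(2S,3R,5E)-2-chloro-3,7-dihydroxy-3,7-dimethyloct-5-en-1-yl]oxy}-6,8-dimethoxy-2H-chromen-2-one (chlorohydrin, not isolated) | COc1cc2ccc(=O)oc2c(OC)c1OC[C@H](Cl)[C@](C)(O)C/C=C/C(C)(C)O | intermediate
11 | 7-{[(2R,3R)-3-[(2E)-4-hydroxy-4-methylpent-2-en-1-yl]-3-methyloxiran-2-yl]methoxy}-6,8-dimethoxy-2H-chromen-2-one | COc1cc2ccc(=O)oc2c(OC)c1OC[C@H]1O[C@]1(C)C/C=C/C(C)(C)O | target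

**Count and risks**

Total step count: 6. Longest linear sequence: 5 steps (steps 1, 2, 3, 4 and 6, from D-threonine).

Steps most likely to fail:

1. Step 6 (proposed new method). The allylindium may bond through its hindered γ-terminus, may undergo reductive 1,4-elimination of its hydroxyl to a diene, may lose E geometry, or the 1,2-induction may be too weak. Fallback with known chemistry, setting out from 6: indium-mediated Barbier allylation with allyl bromide itself (In, THF/H2O), a symmetrical donor with close precedent on α-chloro ketones, should give the chlorohydrin 7-{[(2S,3R)-2-chloro-3-hydroxy-3-methylhex-5-en-1-yl]oxy}-6,8-dimethoxy-2H-chromen-2-one F1. K2CO3 in MeOH should close it to the allyl oxirane 6,8-dimethoxy-7-{[(2R,3R)-3-methyl-3-(prop-2-en-1-yl)oxiran-2-yl]methoxy}-2H-chromen-2-one F2. E-selective cross metathesis of F2 with an excess of 7 (Hoveyda–Grubbs II, CH2Cl2, 40 °C) then installs the (E)-CH=CH–C(CH3)2OH terminus and comes back to the route at 11; the electron-poor, ring-bound coumarin C3=C4 bond should not take part.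

2. Step 4. The β-aryloxy α-chloro ketone may lose the coumarin phenoxide by E1cB elimination, or epimerise at C2 by enolisation, during oxidation and handling. Fallback, setting out from 3, in which the aryl ether is made last so that no phenoxide sits β to the ketone:
   - Selective silylation of the primary hydroxyl (TBSCl, imidazole, CH2Cl2, 0 °C) should give (2S,3S)-4-[(tert-butyldimethylsilyl)oxy]-3-chlorobutan-2-ol F3.
   - Dess–Martin oxidation should give (3S)-4-[(tert-butyldimethylsilyl)oxy]-3-chlorobutan-2-one F4, in which silyloxide is a far poorer β-leaving group.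
   - Barbier coupling of F4 with 9 under the conditions of step 6 should give the chlorohydrin (2S,3R,5E)-1-[(tert-butyldimethylsilyl)oxy]-2-chloro-3,7-dimethyloct-5-ene-3,7-diol F5, closed by K2CO3/MeOH to (3E)-5-[(2R,3R)-3-{[(tert-butyldimethylsilyl)oxy]methyl}-2-methyloxiran-2-yl]-2-methylpent-3-en-2-ol F6.
   - TBAF in THF should release (3E)-5-[(2R,3R)-3-(hydroxymethyl)-2-methyloxiran-2-yl]-2-methylpent-3-en-2-ol F7.
   - Mitsunobu etherification of the primary hydroxyl of F7 with 4 (PPh3, DIAD, THF) comes back to the route at 11; the tertiary alcohol should not react.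

3. Step 3. The two hydroxyls may not be discriminated well, the activated chlorodiol may cyclodehydrate, or the doubly ortho-substituted phenol may couple sluggishly. Fallback, setting out from 3, which replaces phosphonium activation by a cyclic sulfate:
   - SOCl2 (CH2Cl2, 0 °C) should give the cyclic sulfite (4S,5S)-5-chloro-4-methyl-1,3,2-dioxathiane 2-oxide F8.
   - RuCl3 (cat.)/NaIO4 should oxidise it to the cyclic sulfate (4S,5S)-5-chloro-4-methyl-1,3,2-dioxathiane 2,2-dioxide F9.
   - The caesium phenoxide of 4 (Cs2CO3, DMF, rt) should open F9 at the primary carbon to caesium (2S,3S)-3-chloro-4-[(6,8-dimethoxy-2-oxo-2H-chromen-7-yl)oxy]butan-2-yl sulfate F10.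
   - Acid hydrolysis of the sulfate monoester (cat. H2SO4, THF, trace water) comes back to the route at 5.

**Further compounds**

F1 | step 6 | 7-{[(2S,3R)-2-chloro-3-hydroxy-3-methylhex-5-en-1-yl]oxy}-6,8-dimethoxy-2H-chromen-2-one | COc1cc2ccc(=O)oc2c(OC)c1OC[C@H](Cl)[C@](C)(O)CC=C
F2 | step 6 | 6,8-dimethoxy-7-{[(2R,3R)-3-methyl-3-(prop-2-en-1-yl)oxiran-2-yl]methoxy}-2H-chromen-2-one | COc1cc2ccc(=O)oc2c(OC)c1OC[C@H]1O[C@]1(C)CC=C
F3 | step 4 | (2S,3S)-4-[(tert-butyldimethylsilyl)oxy]-3-chlorobutan-2-ol | C[C@@H]([C@H](CO[Si](C)(C)C(C)(C)C)Cl)O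
F4 | step 4 | (3S)-4-[(tert-butyldimethylsilyl)oxy]-3-chlorobutan-2-one | CC(=O)[C@H](CO[Si](C)(C)C(C)(C)C)Cl
F5 | step 4 | (2S,3R,5E)-1-[(tert-butyldimethylsilyl)oxy]-2-chloro-3,7-dimethyloct-5-ene-3,7-diol | CC(C)(C)[Si](C)(C)OC[C@H](Cl)[C@](C)(O)C/C=C/C(C)(C)O
F6 | step 4 | (3E)-5-[(2R,3R)-3-{[(tert-butyldimethylsilyl)oxy]methyl}-2-methyloxiran-2-yl]-2-methylpent-3-en-2-ol | CC(C)(C)[Si](C)(C)OC[C@H]1O[C@]1(C)C/C=C/C(C)(C)O
F7 | step 4 | (3E)-5-[(2R,3R)-3-(hydroxymethyl)-2-methyloxiran-2-yl]-2-methylpent-3-en-2-ol | OC[C@H]1O[C@]1(C)C/C=C/C(C)(C)O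
F8 | step 3 | (4S,5S)-5-chloro-4-methyl-1,3,2-dioxathiane 2-oxide | C[C@@H]([C@H](CO1)Cl)OS1=O
F9 | step 3 | (4S,5S)-5-chloro-4-methyl-1,3,2-dioxathiane 2,2-dioxide | C[C@@H]([C@H](CO1)Cl)OS1(=O)=O
F10 | step 3 | caesium (2S,3S)-3-chloro-4-[(6,8-dimethoxy-2-oxo-2H-chromen-7-yl)oxy]butan-2-yl sulfate | COc1cc2ccc(=O)oc2c(OC)c1OC[C@H](Cl)[C@H](C)OS(=O)(=O)[O-].[Cs+]
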